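The earlier runs and the new flask were generated by integration for an exercise.

Flask green repeats the eta run at 55 °C with the impurity charge lowered from 0.32 mM to 0.21 mM, and it stands for 3.0 d, where eta was read up to 8.00 h. Red and amber change the temperature, and the runs show nothing about that.

in all of them: starting material 0.18 M; reagent 0.198 M; free catalyst 0.90 mM

| charge | second substrate | impurity | temperature | remark | time |
|---|---|---|---|---|---|
| eta | 0.18 M | 0.32 mM | 55 °C | run made earlier |  |
| green | 0.180 M | 0.21 mM | 55 °C |  | 3.0 d |
| red | 0.180 M | 0.21 mM | 85 °C |  | 3.0 d |
| amber | 0.180 M | 0.21 mM | 25 °C |  | 3.0 d |

eta run (percent of the starting material charged)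

| time / h | target / % |
|---|---|
| 0.833 | 13 |
| 2.50 | 26 |
| 5.00 | 41 |
| 8.00 | 51 |

(scatter of a reading: 1.5 percentage points)

* the flask that comes out highest in amount of target, in percent of the starting material charged, or "all alike" when all lie within 1.5 percentage points (green / red / amber / all alike)
* target at the end, in percent of the starting material charged, green
* target at the end, in percent of the starting material charged, red
* target at the end, in percent of the starting material charged, amber

- the earlier runs were read with a standard deviation of 1.5 percentage points
- the earlier runs do not show what temperature does; that part of a forecast is a guess
- no earlier run changes the charge of impurity; that part of a forecast is a guess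

We read eta as second order in starting material and reagent, whose charges are close, so u = y/(1 − y), with y the target fraction, should climb in a straight line while the catalyst lasts. It does not: u climbs at 0.179 h⁻¹ up to the first reading, but at 0.115 h⁻¹ over the last span. Taking that fall as first-order loss of catalyst gives a rate of dying of 0.0727 h⁻¹. Divide the rate of making by the rate of dying and time drops out, leaving 2.47. We call this the catalyst budget: the value of u the catalyst can pay for before it dies. It is a reading and carries the scatter of the readings.

We guess that impurity takes catalyst one for one, so the budget scales with the working catalyst, [free catalyst] − [impurity]: 0.690 mM in green against 0.580 mM in eta. Green's budget is then 2.94. Since 3.0 d is far longer than one catalyst lifetime, we expect green to end at y = u/(1 + u), or 74.6%. Eta's end on the same reckoning is 71.2%, lower because its working catalyst is smaller.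

The forecast picks green, with green 80%, red 78% and amber 52%, and says of red “catalyst death or side reactions may cap it”. Its green stands above ours.

The flasks give green 67.4%, red 39.4% and amber 63.4%, so green is highest.

    free catalyst → spent catalyst A (k = 5.77 × 10⁻⁷ s⁻¹, Ea = 97.0 kJ mol⁻¹)
    second substrate + reagent + free catalyst → free catalyst + second product (k = 0.0167 M⁻² s⁻¹, Ea = 52.0 kJ mol⁻¹)
    free catalyst + impurity → spent catalyst B (k = 0.592 M⁻¹ s⁻¹, Ea = 43.0 kJ mol⁻¹)
    starting material + reagent + free catalyst → free catalyst + target (k = 0.0656 M⁻² s⁻¹, Ea = 51.0 kJ mol⁻¹)
    (constants at 25 °C)

Green ends at u = 2.07 against its budget of 2.94, with free catalyst down to 0.363% and 15.4% of the reagent still there beside 0.0462 M of second product. Now take the neighbour charged with 0.45 M of starting material. Its reagent, catalyst and impurity charges are green's, so we carry over green's budget of 2.94, which as y is 74.6%, but the reagent charge allows 44.0% of that starting material, so we call reagent the limiting reagent there. That neighbour gives 38.8%, with 0.696% of the reagent left and 0.0219 M of second product at 3.00 d.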